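## Retrosynthetic overview

1. The target comes from global O-debenzylation of its hepta-benzyl ether; the E-benzylidene is made by Ramberg–Bäcklund olefination of an indan-1-yl benzyl sulfone (C1 indanol plus a vanillyl thiol).
2. The trans-2,3-diarylindanone comes from Pd-catalysed α-arylation of an (S)-3-arylindanone with 3,5-bis(benzyloxy)bromobenzene; C2 is set trans to C3 under thermodynamic control.
3. The (S)-3-arylindanone comes from CuH-catalysed asymmetric conjugate reduction of a 3-arylindenone, which sets C3.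
4. The indenone five-membered ring, the only ring built in the route, closes by intramolecular aldol condensation of an o-acetylbenzophenone.
5. The diketone comes from brominated 3,5-bis(benzyloxy)benzaldehyde (MeMgBr, then Br/Li exchange) and 2,4-bis(benzyloxy)benzaldehyde, followed by double oxidation.

Assumption: (S)-DTBM-SEGPHOS is taken to give the (S)-ketone in step 7 (the (R)-ligand is used if the first run gives the antipode); C1 of 17 and 24–26 is an inconsequential epimer mixture and is left undefined in the SMILES.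

## Route

Step 1
Reactants: 1 2,4-dihydroxybenzaldehyde
Product: 2 2,4-bis(benzyloxy)benzaldehyde
Conditions: BnBr (2.3 equiv), K2CO3, DMF, 70 °C
Reagents that add atoms: benzyl bromide, BrCc1ccccc1
Why: Williamson ether synthesis; heating is needed to alkylate the hydrogen-bonded 2-OH.

Step 2
Reactants: 3 3,5-bis(benzyloxy)benzaldehyde
Product: 4 3,5-bis(benzyloxy)-2-bromobenzaldehyde
Conditions: NBS (1.05 equiv), MeCN, 0 °C to rt, dark
Reagents that add atoms: N-bromosuccinimide, O=C1CCC(=O)N1Br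
Why: Electrophilic aromatic bromination goes para to one benzyloxy group and ortho to the other (C2), not at the more hindered C4 between the two ethers.

Step 3
Reactants: 4 3,5-bis(benzyloxy)-2-bromobenzaldehyde
Product: 5 rac-1-[3,5-bis(benzyloxy)-2-bromophenyl]ethan-1-ol
Conditions: MeMgBr (1.2 equiv), THF, 0 °C; aqueous work-up
Reagents that add atoms: methylmagnesium bromide, C[Mg]Br
Why: Grignard addition to the aldehyde; the racemic carbinol centre is removed by oxidation in step 5.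

Step 4
Reactants: 5 rac-1-[3,5-bis(benzyloxy)-2-bromophenyl]ethan-1-ol; 2 2,4-bis(benzyloxy)benzaldehyde
Product: 7 1-[3,5-bis(benzyloxy)-2-{[2,4-bis(benzyloxy)phenyl](hydroxy)methyl}phenyl]ethan-1-ol (diastereomer mixture), via dilithiated aryl alkoxide 6 (not isolated)
Conditions: n-BuLi (2.1 equiv), THF, −78 °C; then 2 (1.1 equiv), −78 to 0 °C; H2O
Reagents that add atoms: none
Why: O-deprotonation then fast bromine–lithium exchange gives an aryllithium that adds 1,2 to the aldehyde; both new carbinol centres are oxidised away in step 5.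

Step 5
Reactants: 7 the diol
Product: 8 1-{3,5-bis(benzyloxy)-2-[2,4-bis(benzyloxy)benzoyl]phenyl}ethan-1-one
Conditions: Dess–Martin periodinane (2.6 equiv), CH2Cl2, rt
Reagents that add atoms: none
Why: Dess–Martin oxidation of both benzylic alcohols; the hydroxy-ketone/lactol formed after the first oxidation re-opens and is oxidised to the 1,4-diketone.

Step 6
Reactants: 8 the o-acetylbenzophenone
Product: 10 4,6-bis(benzyloxy)-3-[2,4-bis(benzyloxy)phenyl]-1H-inden-1-one, via racemic 3-hydroxyindanone aldol 9 (not isolated)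
Conditions: KOH (0.2 equiv), EtOH–THF, 50 °C; then p-TsOH·H2O (0.3 equiv), toluene, 80 °C
Reagents that add atoms: none
Why: Intramolecular aldol condensation: the only enolisable position (the acetyl CH3) attacks the twisted benzophenone carbonyl to close the five-membered ring, and the doubly benzylic tertiary aldol ionises under acid and dehydrates to the conjugated indenone.

Step 7
Reactants: 10 the 3-arylindenone
Product: 12 (3S)-4,6-bis(benzyloxy)-3-[2,4-bis(benzyloxy)phenyl]-2,3-dihydro-1H-inden-1-one, via silyl enol ether 11 (not isolated)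
Conditions: Cu(OAc)2·H2O (3 mol %), (S)-DTBM-SEGPHOS (3.3 mol %), (EtO)2MeSiH (2 equiv), toluene, 0 °C to rt; then 1 M HCl, THF, rt
Reagents that add atoms: none
Why: CuH-catalysed asymmetric conjugate reduction delivers hydride to the β-carbon under ligand control, setting C3 as S, and the silyl enol ether shields the ketone from 1,2-reduction until hydrolysis.

Step 8
Reactants: 13 1-bromo-3,5-dimethoxybenzene
Product: 14 5-bromobenzene-1,3-diol
Conditions: BBr3 (2.5 equiv), CH2Cl2, −78 °C to rt; H2O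
Reagents that add atoms: none
Why: Lewis-acid cleavage of the aryl methyl ethers (SN2 attack of bromide on the O-methyl of the boron-complexed ether).

Step 9
Reactants: 14 5-bromobenzene-1,3-diol
Product: 15 1,3-bis(benzyloxy)-5-bromobenzene
Conditions: BnBr (2.3 equiv), K2CO3, DMF, 60 °C
Reagents that add atoms: benzyl bromide, BrCc1ccccc1
Why: Williamson ether synthesis on both phenols.

Step 10
Reactants: 12 the (3S)-3-arylindanone; 15 1,3-bis(benzyloxy)-5-bromobenzene
Product: 16 (2S,3S)-4,6-bis(benzyloxy)-2-[3,5-bis(benzyloxy)phenyl]-3-[2,4-bis(benzyloxy)phenyl]-2,3-dihydro-1H-inden-1-one (2,3-trans)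
Conditions: Pd(OAc)2 (5 mol %), XPhos (10 mol %), NaOt-Bu (2 equiv), toluene, 80 °C; aq. NH4Cl; then DBU (0.2 equiv), CH2Cl2, rt
Reagents that add atoms: none
Why: Pd-catalysed ketone α-arylation (Buchwald–Hartwig type); the product is held as its enolate so it is not arylated twice, and base equilibration of the acidic α-aryl centre gives the more stable trans isomer, so C2 (S) is set by C3 while C3 itself is not enolisable.

Step 11
Reactants: 16 the trans-2,3-diarylindanone
Product: 17 (2S,3S)-4,6-bis(benzyloxy)-2-[3,5-bis(benzyloxy)phenyl]-3-[2,4-bis(benzyloxy)phenyl]-2,3-dihydro-1H-inden-1-ol (C1 epimers; mainly OH cis to the C2 aryl)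
Conditions: NaBH4, THF–MeOH, 0 °C to rt
Reagents that add atoms: none
Why: Hydride reduction of the ketone, mainly anti to the C2 aryl; the C1 configuration is irrelevant because C1 is ionised in step 16 and becomes sp2 in step 18.

Step 12
Reactants: 18 vanillin (4-hydroxy-3-methoxybenzaldehyde)
Product: 19 4-(benzyloxy)-3-methoxybenzaldehyde
Conditions: BnBr (1.1 equiv), K2CO3, DMF, 50 °C
Reagents that add atoms: benzyl bromide, BrCc1ccccc1
Why: Williamson ether synthesis on the single phenol.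

Step 13
Reactants: 19 4-(benzyloxy)-3-methoxybenzaldehyde
Product: 20 [4-(benzyloxy)-3-methoxyphenyl]methanol
Conditions: NaBH4, MeOH, 0 °C
Reagents that add atoms: none
Why: Chemoselective hydride reduction of the aldehyde.

Step 14
Reactants: 20 [4-(benzyloxy)-3-methoxyphenyl]methanol
Product: 21 1-(benzyloxy)-4-(chloromethyl)-2-methoxybenzene
Conditions: SOCl2 (1.2 equiv), CH2Cl2, 0 °C
Reagents that add atoms: thionyl chloride, ClS(Cl)=O
Why: Deoxychlorination of an electron-rich benzylic alcohol through its chlorosulfite.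

Step 15
Reactants: 21 the benzylic chloride
Product: 23 [4-(benzyloxy)-3-methoxyphenyl]methanethiol, via isothiouronium chloride 22 (not isolated)
Conditions: thiourea (1.1 equiv), EtOH, reflux; then 2 M NaOH, reflux, N2; acidify
Reagents that add atoms: thiourea, NC(N)=S
Why: S-alkylation of thiourea then alkaline hydrolysis of the isothiouronium salt gives the thiol without over-alkylation to the sulfide.

Step 16
Reactants: 17 the indan-1-ol; 23 the benzylic thiol
Product: 24 4-(benzyloxy)-3-methoxybenzyl (2S,3S)-4,6-bis(benzyloxy)-2-[3,5-bis(benzyloxy)phenyl]-3-[2,4-bis(benzyloxy)phenyl]-2,3-dihydro-1H-inden-1-yl sulfide (C1 mainly trans to the C2 aryl)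
Conditions: ZnI2 (0.5 equiv), 23 (1.5 equiv), ClCH2CH2Cl, rt to 40 °C
Reagents that add atoms: none
Why: Lewis-acid SN1 thioetherification: the C1 benzylic cation is trapped by the soft thiol anti to the C2 aryl faster than it loses a proton, and C2 and C3 are not touched.

Step 17
Reactants: 24 the sulfide
Product: 25 4-(benzyloxy)-3-methoxybenzyl (2S,3S)-4,6-bis(benzyloxy)-2-[3,5-bis(benzyloxy)phenyl]-3-[2,4-bis(benzyloxy)phenyl]-2,3-dihydro-1H-inden-1-yl sulfone
Conditions: mCPBA (2.2 equiv), CH2Cl2, 0 °C to rt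
Reagents that add atoms: 3-chloroperoxybenzoic acid, OOC(=O)c1cccc(Cl)c1
Why: Peracid oxidation of sulfide to sulfone through the sulfoxide; no alkene is present and the alkoxyarenes are inert at this temperature.

Step 18
Reactants: 25 the sulfone
Product: 28 (1E,2S,3S)-4,6-bis(benzyloxy)-1-[4-(benzyloxy)-3-methoxybenzylidene]-2-[3,5-bis(benzyloxy)phenyl]-3-[2,4-bis(benzyloxy)phenyl]-2,3-dihydro-1H-indene, via α-chloro sulfone 26 (not isolated), via episulfone 27 (not isolated)
Conditions: powdered KOH, CCl4, t-BuOH–H2O (5:1), 60–80 °C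
Reagents that add atoms: none
Why: Ramberg–Bäcklund reaction (Meyers conditions): α-chlorination, 1,3-elimination to the episulfone and loss of SO2 place the double bond exactly between C1 and the benzylic carbon, with the E isomer (aryl away from the peri C7–H) favoured.

Step 19
Reactants: 28 the hepta-O-benzyl ether
Product: 29 (1E,2S,3S)-2-(3,5-dihydroxyphenyl)-3-(2,4-dihydroxyphenyl)-1-(4-hydroxy-3-methoxybenzylidene)-2,3-dihydro-1H-indene-4,6-diol (CNP0122890.1)
Conditions: BCl3 (1 M in CH2Cl2, 14 equiv), pentamethylbenzene (20 equiv), CH2Cl2, −78 °C; quench CHCl3–MeOH at −78 °C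
Reagents that add atoms: none
Why: Lewis-acid O-debenzylation with a cation scavenger cleaves the seven aryl benzyl ethers at −78 °C while the aryl methyl ether, the exocyclic alkene and both stereocentres are left untouched.

## Compound list

1 | 2,4-dihydroxybenzaldehyde | O=Cc1ccc(O)cc1O | starting material
2 | 2,4-bis(benzyloxy)benzaldehyde | O=Cc1ccc(OCc2ccccc2)cc1OCc1ccccc1 | intermediate
3 | 3,5-bis(benzyloxy)benzaldehyde | O=Cc1cc(OCc2ccccc2)cc(OCc2ccccc2)c1 | starting material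
4 | 3,5-bis(benzyloxy)-2-bromobenzaldehyde | O=Cc1cc(OCc2ccccc2)cc(OCc2ccccc2)c1Br | intermediate
5 | rac-1-[3,5-bis(benzyloxy)-2-bromophenyl]ethan-1-ol | CC(O)c1cc(OCc2ccccc2)cc(OCc2ccccc2)c1Br | intermediate
6 | lithium 1-[3,5-bis(benzyloxy)-2-lithiophenyl]ethan-1-olate | [Li]OC(C)c1cc(OCc2ccccc2)cc(OCc2ccccc2)c1[Li] | intermediate
7 | 1-[3,5-bis(benzyloxy)-2-{[2,4-bis(benzyloxy)phenyl](hydroxy)methyl}phenyl]ethan-1-ol (diastereomer mixture) | CC(O)c1cc(OCc2ccccc2)cc(OCc2ccccc2)c1C(O)c1ccc(OCc2ccccc2)cc1OCc1ccccc1 | intermediate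
8 | 1-{3,5-bis(benzyloxy)-2-[2,4-bis(benzyloxy)benzoyl]phenyl}ethan-1-one | CC(=O)c1cc(OCc2ccccc2)cc(OCc2ccccc2)c1C(=O)c1ccc(OCc2ccccc2)cc1OCc1ccccc1 | intermediate
9 | rac-4,6-bis(benzyloxy)-3-[2,4-bis(benzyloxy)phenyl]-3-hydroxy-2,3-dihydro-1H-inden-1-one | O=C1CC(O)(c2ccc(OCc3ccccc3)cc2OCc2ccccc2)c2c(OCc3ccccc3)cc(OCc3ccccc3)cc21 | intermediate
10 | 4,6-bis(benzyloxy)-3-[2,4-bis(benzyloxy)phenyl]-1H-inden-1-one | O=C1C=C(c2ccc(OCc3ccccc3)cc2OCc2ccccc2)c2c(OCc3ccccc3)cc(OCc3ccccc3)cc21 | intermediate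
11 | (1S)-5,7-bis(benzyloxy)-1-[2,4-bis(benzyloxy)phenyl]-3-{[diethoxy(methyl)silyl]oxy}-1H-indene | CCO[Si](C)(OCC)OC1=C[C@@H](c2ccc(OCc3ccccc3)cc2OCc2ccccc2)c2c(OCc3ccccc3)cc(OCc3ccccc3)cc21 | intermediate
12 | (3S)-4,6-bis(benzyloxy)-3-[2,4-bis(benzyloxy)phenyl]-2,3-dihydro-1H-inden-1-one | O=C1C[C@@H](c2ccc(OCc3ccccc3)cc2OCc2ccccc2)c2c(OCc3ccccc3)cc(OCc3ccccc3)cc21 | intermediate
13 | 1-bromo-3,5-dimethoxybenzene | COc1cc(Br)cc(OC)c1 | starting material
14 | 5-bromobenzene-1,3-diol | Oc1cc(O)cc(Br)c1 | intermediate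
15 | 1,3-bis(benzyloxy)-5-bromobenzene | Brc1cc(OCc2ccccc2)cc(OCc2ccccc2)c1 | intermediate
16 | (2S,3S)-4,6-bis(benzyloxy)-2-[3,5-bis(benzyloxy)phenyl]-3-[2,4-bis(benzyloxy)phenyl]-2,3-dihydro-1H-inden-1-one | O=C1[C@H](c2cc(OCc3ccccc3)cc(OCc3ccccc3)c2)[C@@H](c2ccc(OCc3ccccc3)cc2OCc2ccccc2)c2c(OCc3ccccc3)cc(OCc3ccccc3)cc21 | intermediate
17 | (2S,3S)-4,6-bis(benzyloxy)-2-[3,5-bis(benzyloxy)phenyl]-3-[2,4-bis(benzyloxy)phenyl]-2,3-dihydro-1H-inden-1-ol (C1 epimers) | OC1[C@H](c2cc(OCc3ccccc3)cc(OCc3ccccc3)c2)[C@@H](c2ccc(OCc3ccccc3)cc2OCc2ccccc2)c2c(OCc3ccccc3)cc(OCc3ccccc3)cc21 | intermediate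
18 | vanillin (4-hydroxy-3-methoxybenzaldehyde) | COc1cc(C=O)ccc1O | starting material
19 | 4-(benzyloxy)-3-methoxybenzaldehyde | COc1cc(C=O)ccc1OCc1ccccc1 | intermediate
20 | [4-(benzyloxy)-3-methoxyphenyl]methanol | COc1cc(CO)ccc1OCc1ccccc1 | intermediate
21 | 1-(benzyloxy)-4-(chloromethyl)-2-methoxybenzene | COc1cc(CCl)ccc1OCc1ccccc1 | intermediate
22 | S-[4-(benzyloxy)-3-methoxybenzyl]isothiouronium chloride | COc1cc(CSC(N)=[NH2+])ccc1OCc1ccccc1.[Cl-] | intermediate
23 | [4-(benzyloxy)-3-methoxyphenyl]methanethiol | COc1cc(CS)ccc1OCc1ccccc1 | intermediate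
24 | 4-(benzyloxy)-3-methoxybenzyl (2S,3S)-4,6-bis(benzyloxy)-2-[3,5-bis(benzyloxy)phenyl]-3-[2,4-bis(benzyloxy)phenyl]-2,3-dihydro-1H-inden-1-yl sulfide (C1 epimers) | COc1cc(CSC2[C@H](c3cc(OCc4ccccc4)cc(OCc4ccccc4)c3)[C@@H](c3ccc(OCc4ccccc4)cc3OCc3ccccc3)c3c(OCc4ccccc4)cc(OCc4ccccc4)cc32)ccc1OCc1ccccc1 | intermediate
25 | 4-(benzyloxy)-3-methoxybenzyl (2S,3S)-4,6-bis(benzyloxy)-2-[3,5-bis(benzyloxy)phenyl]-3-[2,4-bis(benzyloxy)phenyl]-2,3-dihydro-1H-inden-1-yl sulfone (C1 epimers) | COc1cc(CS(=O)(=O)C2[C@H](c3cc(OCc4ccccc4)cc(OCc4ccccc4)c3)[C@@H](c3ccc(OCc4ccccc4)cc3OCc3ccccc3)c3c(OCc4ccccc4)cc(OCc4ccccc4)cc32)ccc1OCc1ccccc1 | intermediate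
26 | α-chloro derivative of sulfone 25 (chlorine on the exocyclic benzylic carbon) | COc1cc(C(Cl)S(=O)(=O)C2[C@H](c3cc(OCc4ccccc4)cc(OCc4ccccc4)c3)[C@@H](c3ccc(OCc4ccccc4)cc3OCc3ccccc3)c3c(OCc4ccccc4)cc(OCc4ccccc4)cc32)ccc1OCc1ccccc1 | intermediate
27 | spiro episulfone (thiirane 1,1-dioxide spiro-fused at indane C1, bearing the 4-(benzyloxy)-3-methoxyphenyl group) | COc1cc(C2C3(S2(=O)=O)[C@H](c4cc(OCc5ccccc5)cc(OCc5ccccc5)c4)[C@@H](c4ccc(OCc5ccccc5)cc4OCc4ccccc4)c4c(OCc5ccccc5)cc(OCc5ccccc5)cc43)ccc1OCc1ccccc1 | intermediate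
28 | (1E,2S,3S)-4,6-bis(benzyloxy)-1-[4-(benzyloxy)-3-methoxybenzylidene]-2-[3,5-bis(benzyloxy)phenyl]-3-[2,4-bis(benzyloxy)phenyl]-2,3-dihydro-1H-indene | COc1cc(/C=C2/c3cc(OCc4ccccc4)cc(OCc4ccccc4)c3[C@H](c3ccc(OCc4ccccc4)cc3OCc3ccccc3)[C@H]2c2cc(OCc3ccccc3)cc(OCc3ccccc3)c2)ccc1OCc1ccccc1 | intermediate
29 | (1E,2S,3S)-2-(3,5-dihydroxyphenyl)-3-(2,4-dihydroxyphenyl)-1-(4-hydroxy-3-methoxybenzylidene)-2,3-dihydro-1H-indene-4,6-diol | COc1cc(/C=C2/c3cc(O)cc(O)c3[C@H](c3ccc(O)cc3O)[C@H]2c2cc(O)cc(O)c2)ccc1O | target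

## Totals and weak points

Total step count: 19.
Longest linear sequence: 12 (steps 2, 3, 4, 5, 6, 7, 10, 11, 16, 17, 18, 19).

Steps most likely to fail:

**Step 7 (asymmetric CuH reduction).** The β-carbon is hindered and electron-rich, so rate or ee may be poor. The fallback sets out from 10. Zn dust in AcOH at rt reduces the enone to the racemic 3-arylindanone F1. Kinetic resolution by Noyori transfer hydrogenation (RuCl(TsDPEN)(p-cymene), HCO2H–Et3N, rt, run to about 55 % conversion with the catalyst antipode that consumes the (R)-ketone) turns the unwanted enantiomer into the separable cis-(1R,3R)-indanol F2. The unreacted (S)-ketone is recovered by chromatography and rejoins the route at 12.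

**Step 16 (thioetherification through the C1 cation).** The cation can lose the C2 proton to give an indene or undergo a hydride shift. The fallback sets out from 17 and replaces the SN1 step by an SN2 step of reversed polarity. Mitsunobu reaction with thioacetic acid (PPh3, DIAD, THF, 0 °C) gives, with inversion at C1, the S-indanyl thioacetate F3. Methanolysis with K2CO3 in degassed MeOH releases the indane-1-thiol F4 in the flask, which is S-alkylated at once by chloride 21 to give the sulfide, rejoining the route at 24.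

**Step 19 (sevenfold debenzylation beside an acid-sensitive stilbene and one methyl ether).** The fallback sets out from 16 and removes the benzyl groups before the alkene exists. Chloride 21 and Mg in THF at 0 °C give the [4-(benzyloxy)-3-methoxybenzyl]magnesium chloride F5. Its CeCl3-mediated addition to ketone 16 (−78 °C, to suppress enolisation) gives the tertiary carbinol F6. Hydrogenolysis (H2, Pd/C, EtOAc–MeOH, neutral) gives the heptaphenol carbinol F7. Mild, kinetically controlled acid dehydration (PPTS, acetone, rt, stopped before the alkene moves into the ring) then gives the target, rejoining the route at 29.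

## Further compounds

F1 | step 7 | rac-4,6-bis(benzyloxy)-3-[2,4-bis(benzyloxy)phenyl]-2,3-dihydro-1H-inden-1-one | O=C1CC(c2ccc(OCc3ccccc3)cc2OCc2ccccc2)c2c(OCc3ccccc3)cc(OCc3ccccc3)cc21
F2 | step 7 | (1R,3R)-4,6-bis(benzyloxy)-3-[2,4-bis(benzyloxy)phenyl]-2,3-dihydro-1H-inden-1-ol | O[C@@H]1C[C@H](c2ccc(OCc3ccccc3)cc2OCc2ccccc2)c2c(OCc3ccccc3)cc(OCc3ccccc3)cc21
F3 | step 16 | S-{(2S,3S)-4,6-bis(benzyloxy)-2-[3,5-bis(benzyloxy)phenyl]-3-[2,4-bis(benzyloxy)phenyl]-2,3-dihydro-1H-inden-1-yl} ethanethioate | CC(=O)SC1[C@H](c2cc(OCc3ccccc3)cc(OCc3ccccc3)c2)[C@@H](c2ccc(OCc3ccccc3)cc2OCc2ccccc2)c2c(OCc3ccccc3)cc(OCc3ccccc3)cc21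
F4 | step 16 | (2S,3S)-4,6-bis(benzyloxy)-2-[3,5-bis(benzyloxy)phenyl]-3-[2,4-bis(benzyloxy)phenyl]-2,3-dihydro-1H-indene-1-thiol | SC1[C@H](c2cc(OCc3ccccc3)cc(OCc3ccccc3)c2)[C@@H](c2ccc(OCc3ccccc3)cc2OCc2ccccc2)c2c(OCc3ccccc3)cc(OCc3ccccc3)cc21
F5 | step 19 | [4-(benzyloxy)-3-methoxybenzyl]magnesium chloride | COc1cc(C[Mg]Cl)ccc1OCc1ccccc1
F6 | step 19 | (2S,3S)-4,6-bis(benzyloxy)-1-[4-(benzyloxy)-3-methoxybenzyl]-2-[3,5-bis(benzyloxy)phenyl]-3-[2,4-bis(benzyloxy)phenyl]-2,3-dihydro-1H-inden-1-ol | COc1cc(CC2(O)[C@H](c3cc(OCc4ccccc4)cc(OCc4ccccc4)c3)[C@@H](c3ccc(OCc4ccccc4)cc3OCc3ccccc3)c3c(OCc4ccccc4)cc(OCc4ccccc4)cc32)ccc1OCc1ccccc1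
F7 | step 19 | (2S,3S)-2-(3,5-dihydroxyphenyl)-3-(2,4-dihydroxyphenyl)-1-(4-hydroxy-3-methoxybenzyl)-2,3-dihydro-1H-indene-1,4,6-triol | COc1cc(CC2(O)[C@H](c3cc(O)cc(O)c3)[C@@H](c3ccc(O)cc3O)c3c(O)cc(O)cc32)ccc1O
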